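## Analysis of the target

Target 19 (compound numbers as in the list after the steps) is a monocyclic sesquiterpenoid aryl ether. Its single cyclohexanone ring is numbered here C1 (CMe2), C2 (C=O), C3, C4, C5 (C(CH3)OH) and C6 (CH); C6 carries the chain C7–C8–C9(CH3)(OH)–C10–C11, and C11 is bound through oxygen to C7 of a coumarin. There are three stereocentres: C5 (S) and C6 (R) are neighbours on the ring, with the C5 hydroxyl cis to the C6 chain, and C9 (R) lies four bonds from C6 in a freely rotating chain. The ring centres can control each other, but nothing in the ring can control C9, which must be brought in with its configuration already set. The sensitive groups are the coumarin (attacked by organometallics, hydride and hydroxide, and oxidisable), the two tertiary alcohols (dehydration in strong acid, and the C5 hydroxyl can bridge to C2 as a ketal in acidic alcohol) and, in every intermediate where C5 is still a carbonyl, the C6–H, whose epimerisation would scramble C6 against C9. The difficulty lies in the crowding around C6, which sits between the quaternary C1 and the fully substituted C5, in telling apart two ring carbons at carbonyl level (C2 and C5), and in the remote C9. The strategy rests on the fact that C3 and C4 are each α to an oxygen-bearing ring carbon, C2 (the ketone) and C5 (a ketone until its methyl group is added), so the C3–C4 bond of a cyclohexane-1,4-dione joins two enol carbons. Cutting it leaves an open-chain 2,5-dione in which C3 and C4 are both methyl groups, C1 is quaternary and C6 is the only stereocentre of the ring precursor.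

## Retrosynthetic reasoning

19 ⇒ 17 + 18. The C11–O(aryl) bond is cut first. The coumarin would not survive the organometallic, enolisation and anodic steps, so it is attached last. The forward reaction must etherify the primary C11 hydroxyl of triol 17 with the phenol 18 while two tertiary alcohols and the ketone stay untouched.

17 ⇒ 16. The C9 and C11 hydroxyls are tied together as a six-membered isopropylidene ketal. One group then protects both through base, hydride, organometallic and oxidative steps and comes off in mild aqueous acid.

16 ⇒ 15. The C5–CH3 bond is cut. This returns C5 to the ketone level and shows the ring as the 1,4-dione 15. The forward step must add a methyl nucleophile of low basicity to C5 and not to C2, from the face away from the C6 chain, without enolising toward C6.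

15 ⇒ 14 (key disconnection). The C3–C4 bond is cut. Both ends are α-carbons of carbonyl groups, so no polar pairing of them is natural, and the bond is made oxidatively from the bis(silyl enol ether) 14. All other ring bonds involve C1, C5 or C6, the crowded atoms, whereas C3 and C4 are unhindered methylene groups; closing the ring there leaves the hindered bonds to acyclic chemistry. The step forms no stereocentre, so it cannot damage the ones already present.

14 ⇒ 13. The two enol ethers come from the 2,5-dione 13. C2 can enolise only toward C3 because C1 is quaternary; C5 must enolise toward C4 and not toward C6.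

13 ⇒ 12 ⇒ 10. The two methyl ketones are traced to different groups so that they never have to be distinguished. The C5 ketone with its C4 methyl comes from a vinyl group by oxidation of 12, and the C2 ketone with its C3 methyl comes from the ester of 10 by addition of one carbon. This exposes in 10 an allylic stereocentre (C6) attached to a quaternary ester α-carbon (C1).

10 ⇒ 8 + 9. The C1–C6 bond is cut. It is the bond between the quaternary carbon and the stereocentre, and an enantioselective allylic alkylation of the linear carbonate 8 by the ester enolate equivalent 9 makes it at the substituted allyl terminus. C6 is thereby set by the catalyst, independently of the distant C9.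

8 ⇒ 7 ⇒ 6 ⇒ 4 + 5. The carbonate is the derivative of allylic alcohol 7, which comes from enoate 6 by reduction. The C5=C6 double bond of 6 is cut by olefination of aldehyde 4 with phosphonate 5, which supplies C5 and C4.

4 ⇒ 3 ⇒ 2 ⇒ 1. Aldehyde 4 holds C6–C11 with C9. These are carbons 6 to 1 of (R)-linalool 1: anti-Markovnikov hydration of its vinyl group gives C10–C11–OH (diol 2), the diol is ketalised (3), and cleavage of the trisubstituted alkene makes C6 the aldehyde carbon. The C9 configuration is taken from the chiral pool and never touched.

## Alternatives that were turned down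

Alternative 1: The C5–C6 bond is cut and the C5 oxygen is tied to a carboxyl carbon C7 on C6, so the ring comes from keto acid A1 (C5 methyl ketone, C6 as the α-carbon of the C7 acid, C2 as dioxolane). In the forward direction a chiral isothiourea would turn the activated acid into a C6 ammonium enolate that adds to the C5 ketone; the new alkoxide then acylates itself on C7 and gives the cis-fused β-lactone A2.
- For: one catalytic step makes the ring and both ring stereocentres. The four-membered lactone forces the C5 oxygen and C7 onto the same face, which is the relationship in 19. C2 is masked throughout, so no choice between two ketones arises. On this point it is stronger than the chosen route, where C5 depends on a site- and face-selective addition to a dione.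
- Against: the enolate carbon C6 is neopentyl, the acceptor is a methyl ketone and the ring is six-membered, an unfavourable combination for this reaction. A1 needs its own synthesis of a quaternary carbon beside a ketal. C7 of A2 is only one carbon of the chain, so C8–C11 with the C9 carbinol must be made as a second chiral fragment and joined to C7 beside the crowded C6.
- Comparison: the chosen strategy offers in exchange the complete C6–C11 chain, with C9 from the chiral pool, from the first step, and no fragment union after the ring is closed.

Alternative 2: The C1–C6 bond is cut. (S)-Linalool A3 (the enantiomer of 1, because here the terpene carbinol becomes C5 and not C9) would be converted into epoxy vinyl sulfone A4. A titanocene reagent of trivalent titanium opens the epoxide to the tertiary C1 radical, which adds to C6 of the vinyl sulfone in a 6-exo closure and gives sulfone A5.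
- For: epoxide-opening radical cyclisation is an established way to close rings at a quaternary carbon, so the ring-forming step has firmer precedent than the anodic closure. C5 comes from the chiral pool, and the sulfone at C7 is a handle for chain extension.
- Against: C6 is set relative to C5 in a transition state where the C5 methyl and silyloxy groups are of similar size, so cis/trans control is doubtful. A six-membered exo closure onto an acceptor carried by a fully substituted carbon is slow and competes with reduction of the radical. C9 again needs a second chiral building block, and C7–C8 must be made by alkylating a sulfonyl carbanion that sits beside C6, followed by desulfonylation and oxidation at C2.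
- Comparison: the ring closure is more secure, but two of the three stereocentres are less secure and the route is longer after the ring is made. The chosen route has a catalyst-controlled C6 and takes C9 from 1.

Alternative 3: The ring and C7–C9 are taken from the (S)-Hajos–Parrish ketone A6. Geminal methylation, reduction and ketalisation lead to the cis-hydrindanone A7, and the C5–C9 bond is cut by oxygen insertion: a buffered peracid makes the quaternary C5 migrate with retention and gives δ-lactone A8.
- For: both ring stereocentres come from a robust, scalable amine-catalysed annulation, and the migration fixes the C5–O configuration with certainty. This is the most reliable way among the four of securing C5 and C6 together, and clearly stronger than the chosen route on that point.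
- Against: cis ring fusion must be obtained when the ring-fusion alkene is reduced next to the new gem-dimethyl group. The lactone carbonyl C9 must then become a tertiary carbinol carrying methyl and the C10–C11 arm in an open chain, four bonds from the nearest stereocentre, with only a chiral reagent for control. The sequence is long.
- Comparison: the chosen strategy gives up the security at C5 but receives C9 from 1 and reaches the ring in fewer operations.

Key step: step 11

Assumption: the (Ra,R,R) enantiomer of the phosphoramidite ligand in step 7 is taken to be the one that delivers the nucleophile to the allyl face giving (S) at the new centre of 10; if the sense of induction of this ligand class is the opposite, its mirror image is used and nothing else changes.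

## Route

Step 1
Reactants: 1 (R)-linalool [(3R)-3,7-dimethylocta-1,6-dien-3-ol]
Product: 2 (3R)-3,7-dimethyloct-6-ene-1,3-diol
Conditions: 9-BBN (2.2 equiv), THF, 0 °C to rt; then NaOH, H2O2, 0 °C
Reagents that add atoms: hydrogen peroxide, OO
Why: Hydroboration–oxidation; 9-BBN adds to the monosubstituted vinyl group far faster than to the trisubstituted alkene and places boron on the terminal carbon, so oxidation gives the primary alcohol (C11). One equivalent of borane is consumed by the tertiary O–H, and the carbinol centre (later C9) is not involved.

Step 2
Reactants: 2 (3R)-3,7-dimethyloct-6-ene-1,3-diol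
Product: 3 (4R)-2,2,4-trimethyl-4-(4-methylpent-3-en-1-yl)-1,3-dioxane
Conditions: Me2C(OMe)2, PPTS (cat.), CH2Cl2, rt
Reagents that add atoms: 2,2-dimethoxypropane, COC(C)(C)OC
Why: Acid-catalysed transketalisation; the 1,3-diol closes a six-membered isopropylidene ketal that masks both hydroxyls through the basic, reducing, organometallic and oxidative steps that follow.

Step 3
Reactants: 3 (4R)-2,2,4-trimethyl-4-(4-methylpent-3-en-1-yl)-1,3-dioxane
Product: 4 3-[(4R)-2,2,4-trimethyl-1,3-dioxan-4-yl]propanal
Conditions: O3, CH2Cl2, NaHCO3, −78 °C; then PPh3, −78 °C to rt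
Reagents that add atoms: ozone, [O-][O+]=O
Why: Ozonolysis with reductive work-up; the only alkene is cleaved and the ketal is inert, so C6 appears as the aldehyde carbon.

Step 4
Reactants: 4 3-[(4R)-2,2,4-trimethyl-1,3-dioxan-4-yl]propanal; 5 triethyl phosphonoacetate
Product: 6 ethyl (2E)-5-[(4R)-2,2,4-trimethyl-1,3-dioxan-4-yl]pent-2-enoate
Conditions: NaH, THF, 0 °C to rt
Reagents that add atoms: none
Why: Horner–Wadsworth–Emmons olefination; the stabilised phosphonate anion gives the (E)-enoate and adds C5 and C4.

Step 5
Reactants: 6 ethyl (2E)-5-[(4R)-2,2,4-trimethyl-1,3-dioxan-4-yl]pent-2-enoate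
Product: 7 (2E)-5-[(4R)-2,2,4-trimethyl-1,3-dioxan-4-yl]pent-2-en-1-ol
Conditions: iBu2AlH (2.5 equiv), CH2Cl2, −78 °C; aq. potassium sodium tartrate
Reagents that add atoms: none
Why: 1,2-Reduction of the unsaturated ester by the aluminium hydride; at −78 °C the ketal and the alkene geometry are kept.

Step 6
Reactants: 7 (2E)-5-[(4R)-2,2,4-trimethyl-1,3-dioxan-4-yl]pent-2-en-1-ol
Product: 8 methyl (2E)-5-[(4R)-2,2,4-trimethyl-1,3-dioxan-4-yl]pent-2-en-1-yl carbonate
Conditions: ClCO2Me, pyridine, CH2Cl2, 0 °C
Reagents that add atoms: methyl chloroformate, COC(=O)Cl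
Why: O-Acylation of the primary allylic alcohol; the methyl carbonate is the leaving group for the allylic substitution and releases methoxide on ionisation, which activates the silyl ketene acetal.

Step 7
Reactants: 8 methyl (2E)-5-[(4R)-2,2,4-trimethyl-1,3-dioxan-4-yl]pent-2-en-1-yl carbonate; 9 1-methoxy-2-methyl-1-(trimethylsilyloxy)prop-1-ene (trimethylsilyl ketene acetal of methyl isobutyrate)
Product: 10 methyl (3S)-2,2-dimethyl-3-{2-[(4R)-2,2,4-trimethyl-1,3-dioxan-4-yl]ethyl}pent-4-enoate
Conditions: [Ir(cod)Cl]2 (2 mol%), (Ra,R,R)-binaphthol N,N-bis(1-phenylethyl)phosphoramidite (4 mol%), n-PrNH2 (pre-activation), 9 (2 equiv), THF, rt to 50 °C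
Reagents that add atoms: none
Why: Iridium-catalysed asymmetric allylic alkylation with a silyl ketene acetal as ester enolate; the cyclometallated iridium–phosphoramidite complex ionises the linear carbonate and directs the nucleophile to the substituted allyl terminus, forming C1–C6 in the branched product. The face of attack, and so (S) at the new centre, is fixed by the ligand, the C9 centre being too remote to interfere.

Step 8
Reactants: 10 methyl (3S)-2,2-dimethyl-3-{2-[(4R)-2,2,4-trimethyl-1,3-dioxan-4-yl]ethyl}pent-4-enoate
Product: 12 (4S)-3,3-dimethyl-4-{2-[(4R)-2,2,4-trimethyl-1,3-dioxan-4-yl]ethyl}hex-5-en-2-one, via α-silyl ketone lithium enolate 11 (not isolated)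
Conditions: Me3SiCH2Li (2.5 equiv), pentane/THF, 0 °C to rt; then MeOH, rt; aq. NH4Cl
Reagents that add atoms: (trimethylsilyl)methyllithium, [Li]C[Si](C)(C)C
Why: Acyl substitution of the ester by the silylmethyl anion; the α-silyl ketone is deprotonated by the second equivalent to enolate 11, which cannot add further, and methanol then protonates it and cleaves the C–Si bond to leave the methyl ketone (C3 introduced). C6–H is not acidic at this stage.

Step 9
Reactants: 12 (4S)-3,3-dimethyl-4-{2-[(4R)-2,2,4-trimethyl-1,3-dioxan-4-yl]ethyl}hex-5-en-2-one
Product: 13 (4R)-3,3-dimethyl-4-{2-[(4R)-2,2,4-trimethyl-1,3-dioxan-4-yl]ethyl}hexane-2,5-dione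
Conditions: PdCl2 (10 mol%), Cu(OAc)2 (20 mol%), O2 (1 atm), DMA/H2O (7:1), rt
Reagents that add atoms: water, O
Why: Wacker oxidation; Markovnikov hydroxypalladation of the terminal alkene gives the methyl ketone (C5=O, C4 methyl), the classical route from γ,δ-unsaturated ketones to 1,4-diketones. Re-oxidation by Cu(OAc)2 keeps the medium near neutral, so the ketal and the C6–H should not be disturbed (the descriptor changes to R only because C5 gains priority).

Step 10
Reactants: 13 (4R)-3,3-dimethyl-4-{2-[(4R)-2,2,4-trimethyl-1,3-dioxan-4-yl]ethyl}hexane-2,5-dione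
Product: 14 (4R)-2,5-bis(tert-butyldimethylsilyloxy)-3,3-dimethyl-4-{2-[(4R)-2,2,4-trimethyl-1,3-dioxan-4-yl]ethyl}hexa-1,5-diene
Conditions: TBSOTf (2.5 equiv), Et3N (5 equiv), CH2Cl2, −78 to 0 °C
Reagents that add atoms: tert-butyldimethylsilyl trifluoromethanesulfonate, CC(C)(C)[Si](C)(C)OS(=O)(=O)C(F)(F)F
Why: Soft enolisation with silyl triflate and amine; C2 can enolise only toward its methyl group because C1 is quaternary, and C5 enolises toward its methyl group because deprotonation at C6 would give a tetrasubstituted enol ether crowded by C1. No free enolate is formed, so aldol closure of the 1,4-diketone and epimerisation at C6 are avoided; tert-butyldimethylsilyl is chosen over trimethylsilyl so that the enol ethers withstand the methanolic electrolyte of step 11.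

Step 11
Reactants: 14 (4R)-2,5-bis(tert-butyldimethylsilyloxy)-3,3-dimethyl-4-{2-[(4R)-2,2,4-trimethyl-1,3-dioxan-4-yl]ethyl}hexa-1,5-diene
Product: 15 (3R)-2,2-dimethyl-3-{2-[(4R)-2,2,4-trimethyl-1,3-dioxan-4-yl]ethyl}cyclohexane-1,4-dione
Conditions: undivided cell, reticulated vitreous carbon anode, Pt cathode, constant current (ca. 2.2 F per mol), 0.1 M LiClO4, MeOH/CH2Cl2 (1:4), 2,6-lutidine (4 equiv), 0 °C
Reagents that add atoms: none
Why: Proposed new method: at the carbon anode one silyl enol ether loses an electron to give a radical cation whose terminal carbon is attacked by the nucleophilic terminal carbon of the second enol ether (C3–C4 bond); the resulting α-silyloxy radical is oxidised further and methanol removes both silyl groups to give the 1,4-diketone, with 2,6-lutidine as buffer and hydrogen evolved at the cathode. The closest known reaction types are the intramolecular anodic coupling of an enol ether radical cation with a second tethered enol ether, which gives 1,4-dicarbonyl equivalents, and the coupling of silyl enol ethers to 1,4-diketones by one-electron oxidants such as (NH4)2Ce(NO3)6; what is new is that the tether joins the two oxygen-bearing carbons. The six-membered ring therefore closes 6-endo-trig with respect to each π bond, both carbons of each alkene ending up in the ring. This mode should win over 5-exo attack on an oxygen-bearing carbon because it joins the nucleophilic terminus of one enol ether to the electrophilic terminus of the radical cation and leaves an oxygen-stabilised radical, whereas 5-exo attack would give a primary radical and a new fully substituted centre beside the crowded C6. No stereocentre is created: C3 and C4 become methylene groups and C2 and C5 carbonyl carbons. The selectivity required is intramolecular coupling ahead of solvent capture or desilylation of the radical cation; the gem-dimethyl group at C1 holds the two enol ethers close, the methanol content is kept low and the silyl groups are the robust tert-butyldimethylsilyl. The C6 centre should be preserved because no enolate or strong acid is present and C6–H is never part of an enol ether.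

Step 12
Reactants: 15 (3R)-2,2-dimethyl-3-{2-[(4R)-2,2,4-trimethyl-1,3-dioxan-4-yl]ethyl}cyclohexane-1,4-dione
Product: 16 (3R,4S)-4-hydroxy-2,2,4-trimethyl-3-{2-[(4R)-2,2,4-trimethyl-1,3-dioxan-4-yl]ethyl}cyclohexan-1-one
Conditions: MeLi (1.2 equiv), CeCl3 (anhydrous, 1.3 equiv), THF, −78 °C; aq. NH4Cl
Reagents that add atoms: methyllithium, [Li]C
Why: 1,2-Addition of an organocerium reagent, whose low basicity should prevent enolisation toward C6; the C5 ketone (secondary α-carbon) is expected to react before C2, which is flanked by the quaternary C1. With the C6 chain equatorial the axial face of C5 is blocked by the syn-axial methyl group on C1, so methyl should enter equatorially and leave the hydroxyl axial and cis to the C6 chain, which is (S) at C5.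

Step 13
Reactants: 16 (3R,4S)-4-hydroxy-2,2,4-trimethyl-3-{2-[(4R)-2,2,4-trimethyl-1,3-dioxan-4-yl]ethyl}cyclohexan-1-one
Product: 17 (3R,4S)-3-[(3R)-3,5-dihydroxy-3-methylpentyl]-4-hydroxy-2,2,4-trimethylcyclohexan-1-one
Conditions: AcOH/H2O/THF (3:1:1), rt
Reagents that add atoms: none
Why: Acid hydrolysis of the isopropylidene ketal; weak aqueous acid without an alcohol solvent should spare the tertiary alcohols and avoid a bridged ketal between the C5 hydroxyl and C2.

Step 14
Reactants: 17 (3R,4S)-3-[(3R)-3,5-dihydroxy-3-methylpentyl]-4-hydroxy-2,2,4-trimethylcyclohexan-1-one; 18 umbelliferone (7-hydroxy-2H-chromen-2-one)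
Product: 19 7-{[(3R)-3-hydroxy-5-[(1R,6S)-6-hydroxy-2,2,6-trimethyl-3-oxocyclohexyl]-3-methylpentyl]oxy}-2H-chromen-2-one (target)
Conditions: PPh3, DIAD, THF, 0 °C to rt
Reagents that add atoms: none
Why: Mitsunobu etherification; the acidic phenol displaces the activated primary C11 hydroxyl, while the two tertiary alcohols are not activated. The coumarin is introduced last and meets no base, nucleophile or oxidant.

## Compound list

1 | (R)-linalool, (3R)-3,7-dimethylocta-1,6-dien-3-ol | C=C[C@](C)(O)CCC=C(C)C | starting material
2 | (3R)-3,7-dimethyloct-6-ene-1,3-diol | CC(C)=CCC[C@@](C)(O)CCO | intermediate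
3 | (4R)-2,2,4-trimethyl-4-(4-methylpent-3-en-1-yl)-1,3-dioxane | CC(C)=CCC[C@]1(C)CCOC(C)(C)O1 | intermediate
4 | 3-[(4R)-2,2,4-trimethyl-1,3-dioxan-4-yl]propanal | O=CCC[C@]1(C)CCOC(C)(C)O1 | intermediate
5 | triethyl phosphonoacetate | CCOC(=O)CP(=O)(OCC)OCC | starting material
6 | ethyl (2E)-5-[(4R)-2,2,4-trimethyl-1,3-dioxan-4-yl]pent-2-enoate | CCOC(=O)/C=C/CC[C@]1(C)CCOC(C)(C)O1 | intermediate
7 | (2E)-5-[(4R)-2,2,4-trimethyl-1,3-dioxan-4-yl]pent-2-en-1-ol | OC/C=C/CC[C@]1(C)CCOC(C)(C)O1 | intermediate
8 | methyl (2E)-5-[(4R)-2,2,4-trimethyl-1,3-dioxan-4-yl]pent-2-en-1-yl carbonate | COC(=O)OC/C=C/CC[C@]1(C)CCOC(C)(C)O1 | intermediate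
9 | 1-methoxy-2-methyl-1-(trimethylsilyloxy)prop-1-ene | COC(O[Si](C)(C)C)=C(C)C | starting material
10 | methyl (3S)-2,2-dimethyl-3-{2-[(4R)-2,2,4-trimethyl-1,3-dioxan-4-yl]ethyl}pent-4-enoate | COC(=O)C(C)(C)[C@H](C=C)CC[C@]1(C)CCOC(C)(C)O1 | intermediate
11 | (4S)-3,3-dimethyl-4-{2-[(4R)-2,2,4-trimethyl-1,3-dioxan-4-yl]ethyl}-1-(trimethylsilyl)hex-5-en-2-one, present as its lithium enolate | C[Si](C)(C)CC(=O)C(C)(C)[C@H](C=C)CC[C@]1(C)CCOC(C)(C)O1 | intermediate (not isolated)
12 | (4S)-3,3-dimethyl-4-{2-[(4R)-2,2,4-trimethyl-1,3-dioxan-4-yl]ethyl}hex-5-en-2-one | CC(=O)C(C)(C)[C@H](C=C)CC[C@]1(C)CCOC(C)(C)O1 | intermediate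
13 | (4R)-3,3-dimethyl-4-{2-[(4R)-2,2,4-trimethyl-1,3-dioxan-4-yl]ethyl}hexane-2,5-dione | CC(=O)C(C)(C)[C@H](C(C)=O)CC[C@]1(C)CCOC(C)(C)O1 | intermediate
14 | (4R)-2,5-bis(tert-butyldimethylsilyloxy)-3,3-dimethyl-4-{2-[(4R)-2,2,4-trimethyl-1,3-dioxan-4-yl]ethyl}hexa-1,5-diene | C=C(O[Si](C)(C)C(C)(C)C)C(C)(C)[C@@H](CC[C@]1(C)CCOC(C)(C)O1)C(=C)O[Si](C)(C)C(C)(C)C | intermediate
15 | (3R)-2,2-dimethyl-3-{2-[(4R)-2,2,4-trimethyl-1,3-dioxan-4-yl]ethyl}cyclohexane-1,4-dione | CC1(C)C(=O)CCC(=O)[C@@H]1CC[C@]2(C)CCOC(C)(C)O2 | intermediate
16 | (3R,4S)-4-hydroxy-2,2,4-trimethyl-3-{2-[(4R)-2,2,4-trimethyl-1,3-dioxan-4-yl]ethyl}cyclohexan-1-one | CC1(C)C(=O)CC[C@](C)(O)[C@@H]1CC[C@]2(C)CCOC(C)(C)O2 | intermediate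
17 | (3R,4S)-3-[(3R)-3,5-dihydroxy-3-methylpentyl]-4-hydroxy-2,2,4-trimethylcyclohexan-1-one | CC1(C)C(=O)CC[C@](C)(O)[C@@H]1CC[C@@](C)(O)CCO | intermediate
18 | umbelliferone, 7-hydroxy-2H-chromen-2-one | Oc1ccc2ccc(=O)oc2c1 | starting material
19 | 7-{[(3R)-3-hydroxy-5-[(1R,6S)-6-hydroxy-2,2,6-trimethyl-3-oxocyclohexyl]-3-methylpentyl]oxy}-2H-chromen-2-one | CC1(C)C(=O)CC[C@](C)(O)[C@@H]1CC[C@@](C)(O)CCOc1ccc2ccc(=O)oc2c1 | target

## Step count and least certain steps

Total: 14 steps. Longest linear sequence: 14 steps, from 1 (compounds 5, 9 and 18 are bought).

Step 11 (key step, proposed new method).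
- What may go wrong: capture of the radical cation by methanol, or loss of a silyl group before the C–C bond forms (this returns 13, which can be recycled); oligomerisation through intermolecular coupling; cleavage of the C1–C6 bond in the cyclised radical cation, the oxidative counterpart of a Cope rearrangement of this 1,5-diene. The cause is that a closure that is endo at both alkenes is slower than the exo closures on which the precedent rests.
- Fallback (known chemistry, polar formation of the same bond): it sets out from 12 and comes back at 15. N-Bromosuccinimide in wet DMSO converts the vinyl group of 12 into the bromohydrin F1 (Br on C4, OH on C5, both C5 epimers). Et3SiOTf and 2,6-lutidine give the triethylsilyl ether F2, the ring–chain equilibrium of the γ-hydroxy ketone being drained toward the open form. KN(SiMe3)2 in THF at −78 °C forms the only possible enolate, at C3, which displaces bromide in a 6-exo-tet alkylation with the enolate double bond inside the forming ring, to give the 4-silyloxycyclohexanone F3. Bu4NF gives the 4-hydroxycyclohexanone F4, and Dess–Martin oxidation gives 15. C6 is never α to a carbonyl on this path until 15.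

Step 7.
- What may go wrong: erosion of branched over linear regioselectivity and of facial control, or slow C–C bond formation, because a tetrasubstituted ketene acetal must attack the substituted end of an alkyl-substituted allyl unit.
- Fallback (chirality transfer in place of catalyst control at the bond-forming step): it sets out from 4 and comes back at 13. Wittig reaction of 4 with Ph3P=C(CH3)C(=O)CH3 gives the (E)-enone F5. Corey–Bakshi–Shibata reduction with the B-methyl oxazaborolidine from (S)-diphenylprolinol and catecholborane should give the (R)-allylic alcohol F6, the alkenyl group acting as the large substituent. Isobutyryl chloride and pyridine give the isobutyrate F7. LiN(iPr)2 and Me3SiCl in THF (−78 °C, then warming) form the silyl ketene acetal, which has no geometry to control because both α-substituents are methyl. Ireland–Claisen rearrangement through a chair with the carbinol methyl equatorial forms C1–C6 on the face from which the C–O bond departs and should give acid F8 with (S) at C6 and an (E)-alkene. Excess MeLi converts the acid into methyl ketone F9, and ozonolysis (O3, then PPh3) cleaves the trisubstituted alkene to give 13.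

Step 10.
- What may go wrong: intramolecular aldol closure of the 1,4-diketone to a five-membered ring once one carbonyl is activated, opening of the isopropylidene ketal by the silyl triflate, or enolisation toward C6.
- Fallback (the two enol ethers are installed one after the other, so that an enolate never faces a ketone): it sets out from 10 and comes back at 14. Wacker oxidation of 10 under the conditions of step 9 gives keto ester F10. KN(SiMe3)2 and TBSCl in THF at −78 °C give the enol ether F11, the hindered ester being a poor acceptor at this temperature. Me3SiCH2Li followed by a brief cold methanol quench converts the ester into the methyl ketone F12. A second treatment with KN(SiMe3)2 and TBSCl silylates the C2 ketone, whose only enolisable position is C3, and gives 14.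

Step 12.
- What may go wrong: insufficient discrimination between the C5 and C2 carbonyl groups; poor facial selectivity if the dione reacts through a twist conformer or through the chair with the C6 chain axial; over-addition; epimerisation at C6 through enolisation.
- Fallback (reversible, sterically demanding C–C bond formation in place of direct methyl addition): it sets out from 15 and comes back at 16. Dimethylsulfoxonium methylide (Me3S(O)I, NaH, DMSO) adds reversibly to the less hindered C5 carbonyl and should place the new C–C bond equatorial, giving the spiro-epoxide F13 with oxygen axial and cis to the chain. LiBHEt3 opens the epoxide at its CH2 carbon to the tertiary alcohol and reduces the C2 ketone, giving diol F14. Dess–Martin oxidation of the secondary alcohol returns the ketone and gives 16.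

Step 9.
- What may go wrong: migration of the terminal alkene toward C6 through a palladium hydride, which would destroy the stereocentre; aldehyde formation under the directing influence of the C2 carbonyl; slow turnover at the hindered allylic position; ketal hydrolysis if acid builds up.
- Fallback (radical hydration in place of palladium oxidation): it sets out from 12 and comes back at 13. Mukaiyama hydration (Co(acac)2 cat., PhSiH3, O2, iPrOH) gives the Markovnikov secondary alcohol F15 without alkene migration, and Dess–Martin oxidation gives 13.

## Further compounds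

F1 | step 11 | bromohydrin of 12: (4R)-4-(2-bromo-1-hydroxyethyl)-3,3-dimethyl-6-[(4R)-2,2,4-trimethyl-1,3-dioxan-4-yl]hexan-2-one, both carbinol epimers | CC(=O)C(C)(C)[C@H](C(O)CBr)CC[C@]1(C)CCOC(C)(C)O1
F2 | step 11 | triethylsilyl ether of F1 | CC(=O)C(C)(C)[C@H](C(O[Si](CC)(CC)CC)CBr)CC[C@]1(C)CCOC(C)(C)O1
F3 | step 11 | (3R)-2,2-dimethyl-4-(triethylsilyloxy)-3-{2-[(4R)-2,2,4-trimethyl-1,3-dioxan-4-yl]ethyl}cyclohexan-1-one, both C4 epimers | CC1(C)C(=O)CCC(O[Si](CC)(CC)CC)[C@@H]1CC[C@]2(C)CCOC(C)(C)O2
F4 | step 11 | (3R)-4-hydroxy-2,2-dimethyl-3-{2-[(4R)-2,2,4-trimethyl-1,3-dioxan-4-yl]ethyl}cyclohexan-1-one, both C4 epimers | CC1(C)C(=O)CCC(O)[C@@H]1CC[C@]2(C)CCOC(C)(C)O2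
F5 | step 7 | (3E)-3-methyl-6-[(4R)-2,2,4-trimethyl-1,3-dioxan-4-yl]hex-3-en-2-one | CC(=O)/C(C)=C/CC[C@]1(C)CCOC(C)(C)O1
F6 | step 7 | (2R,3E)-3-methyl-6-[(4R)-2,2,4-trimethyl-1,3-dioxan-4-yl]hex-3-en-2-ol | C[C@@H](O)/C(C)=C/CC[C@]1(C)CCOC(C)(C)O1
F7 | step 7 | (2R,3E)-3-methyl-6-[(4R)-2,2,4-trimethyl-1,3-dioxan-4-yl]hex-3-en-2-yl 2-methylpropanoate | CC(C)C(=O)O[C@H](C)/C(C)=C/CC[C@]1(C)CCOC(C)(C)O1
F8 | step 7 | (3S,4E)-2,2,4-trimethyl-3-{2-[(4R)-2,2,4-trimethyl-1,3-dioxan-4-yl]ethyl}hex-4-enoic acid | OC(=O)C(C)(C)[C@H](/C(C)=C/C)CC[C@]1(C)CCOC(C)(C)O1
F9 | step 7 | (4S,5E)-3,3,5-trimethyl-4-{2-[(4R)-2,2,4-trimethyl-1,3-dioxan-4-yl]ethyl}hept-5-en-2-one | CC(=O)C(C)(C)[C@H](/C(C)=C/C)CC[C@]1(C)CCOC(C)(C)O1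
F10 | step 10 | methyl (3R)-3-acetyl-2,2-dimethyl-5-[(4R)-2,2,4-trimethyl-1,3-dioxan-4-yl]pentanoate | COC(=O)C(C)(C)[C@H](C(C)=O)CC[C@]1(C)CCOC(C)(C)O1
F11 | step 10 | methyl (3R)-3-[1-(tert-butyldimethylsilyloxy)ethenyl]-2,2-dimethyl-5-[(4R)-2,2,4-trimethyl-1,3-dioxan-4-yl]pentanoate | COC(=O)C(C)(C)[C@H](C(=C)O[Si](C)(C)C(C)(C)C)CC[C@]1(C)CCOC(C)(C)O1
F12 | step 10 | (4R)-5-(tert-butyldimethylsilyloxy)-3,3-dimethyl-4-{2-[(4R)-2,2,4-trimethyl-1,3-dioxan-4-yl]ethyl}hex-5-en-2-one | CC(=O)C(C)(C)[C@H](C(=C)O[Si](C)(C)C(C)(C)C)CC[C@]1(C)CCOC(C)(C)O1
F13 | step 12 | (3S,4R)-5,5-dimethyl-4-{2-[(4R)-2,2,4-trimethyl-1,3-dioxan-4-yl]ethyl}-1-oxaspiro[2.5]octan-6-one | CC1(C)C(=O)CC[C@@]2(CO2)[C@@H]1CC[C@]3(C)CCOC(C)(C)O3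
F14 | step 12 | (3R,4S)-2,2,4-trimethyl-3-{2-[(4R)-2,2,4-trimethyl-1,3-dioxan-4-yl]ethyl}cyclohexane-1,4-diol, both C1 epimers | CC1(C)C(O)CC[C@](C)(O)[C@@H]1CC[C@]2(C)CCOC(C)(C)O2
F15 | step 9 | (4R)-5-hydroxy-3,3-dimethyl-4-{2-[(4R)-2,2,4-trimethyl-1,3-dioxan-4-yl]ethyl}hexan-2-one, both C5 epimers | CC(=O)C(C)(C)[C@H](C(C)O)CC[C@]1(C)CCOC(C)(C)O1
A1 | alternative 1 | 3-methyl-3-[2-(3-oxobutyl)-1,3-dioxolan-2-yl]butanoic acid | CC(=O)CCC1(OCCO1)C(C)(C)CC(O)=O
A2 | alternative 1 | cis-fused bicyclic β-lactone with C2 as dioxolane | CC1(C)C2(OCCO2)CC[C@]3(C)OC(=O)[C@H]13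
A3 | alternative 2 | (S)-linalool | C=C[C@@](C)(O)CCC=C(C)C
A4 | alternative 2 | 6,7-epoxide of the triethylsilyl ether of (S)-linalool with the vinyl group as (E)-2-(phenylsulfonyl)ethenyl | CC1(C)OC1CC[C@](C)(O[Si](CC)(CC)CC)/C=C/S(=O)(=O)c1ccccc1
A5 | alternative 2 | cyclised C7 sulfone with C2 alcohol and C5 triethylsilyl ether | CC1(C)[C@H](O)CC[C@](C)(O[Si](CC)(CC)CC)[C@@H]1CS(=O)(=O)c1ccccc1
A6 | alternative 3 | (S)-Hajos–Parrish ketone, (7aS)-7a-methyl-2,3,7,7a-tetrahydro-1H-indene-1,5(6H)-dione | C[C@]12CCC(=O)C=C1CCC2=O
A7 | alternative 3 | cis-hydrindanone with C1 gem-dimethyl and C2 as dioxolane | CC1(C)C2(OCCO2)CC[C@]3(C)C(=O)CC[C@H]13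
A8 | alternative 3 | cis-fused δ-lactone holding C1 to C9, C2 as dioxolane | CC1(C)C2(OCCO2)CC[C@]3(C)OC(=O)CC[C@H]13
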